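## Structural features

The target is one cyclohex-2-ene ring carrying three hydroxyl groups and one unbranched C17 chain, (E)-heptadec-12-en-1-yl, attached at a quaternary, tertiary-allylic carbinol carbon. With the working locants C1 (chain-bearing carbinol), C2=C3, C4 and C5 (secondary carbinols) and C6 (CH2), the configuration is 1R,4R,5R; the systematic name is (1R,2R,4R)-4-[(E)-heptadec-12-en-1-yl]cyclohex-5-ene-1,2,4-triol. The C4 and C5 hydroxyls are trans, and the C4 hydroxyl is cis to the C1 hydroxyl. C4 and C5 are contiguous, but C1 is separated from C4 by the C2=C3 bond and from C5 by C6, so no stereocentre stands next to C1. Both allylic carbinols ionise easily and the ring is two dehydrations away from an alkylphenol, so acid must be avoided in the endgame; the isolated E alkene in the chain rules out late unselective hydrogenation, peracid or osmium chemistry. The real difficulty is to fix the lone quaternary centre absolutely and to relate it to a trans-diol on the far side of the ring with very few protecting groups. The key step uses the fact that C4 and C5 are adjacent carbinol carbons lying between the Z alkene and C6: they are a pinacol retron, with C4 coming from an enal carbonyl held in place by C2=C3 and C5 from an alkanal.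

## Logic of the disconnections

22 ⇒ 21. Only the O–Si bond at the C1 oxygen is cut. The tertiary hydroxyl must be masked while low-valent titanium is present, because a free OH would protonate the reagent and bind the metal; a trialkylsilyl ether is the one mask that comes off without acid. Nothing is gained in skeleton. The demand is a fluoride cleavage mild enough for a triol that aromatises under acid.

21 ⇒ 20. The C4–C5 bond is cut, which opens the ring and turns both secondary carbinols into aldehydes. This is the only ring bond flanked by two oxygenated carbons. The cut removes the ring and two of the three stereocentres and leaves C1 as the single stereocentre. The forward step must close a six-membered ring reductively, give the trans-diol, and choose a face under the influence of C1 alone.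

20 ⇒ 18. Both C=O groups are traced back to primary triethylsilyl ethers. 20 holds a Z-enal and a β-silyloxy aldehyde and should not be stored, so it is unveiled in one operation from a stable precursor. A plan that silylates the 1,3-diol and then oxidises twice cannot work while the C4 oxygen still carries a tert-butyldimethylsilyl group; it would need a doubtful selective cleavage of a primary tert-butyldimethylsilyl ether beside a tertiary triethylsilyl ether. In 18 all three oxygens carry the same silyl group, and the primary/tertiary difference alone provides the discrimination. The demand is oxidation at the two primary positions only, without loss of alkene geometry or elimination of silanol.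

18 ⇒ 17 ⇒ 16. Only O–Si bonds change. The C4 oxygen had to differ from the C5 oxygen earlier (one free hydroxyl to direct epoxidation and hydride delivery, the other masked) but must be equivalent to it at the end. The demand is a fluoride cleavage and a silylation strong enough for the tertiary allylic alcohol.

16 ⇒ 15. The C6–H bond is replaced by an epoxide C6–O bond. A 1,3-diol with a tertiary carbinol stereocentre is the retron of hydride opening of a 2,3-epoxy alcohol at its C2. The gain is that C1 now sits in an epoxide that a reagent-controlled reaction can make. The demand is hydride entry at C6 only, not at C1 and not in the conjugate sense through the neighbouring alkene.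

15 ⇒ 14. The two epoxide C–O bonds are cut. The allylic alcohol allows a titanium–tartrate epoxidation to set C1 absolutely, and 14 is achiral. The demand is the correct tartrate enantiomer: the unnatural D-(−) ester gives the required centre, the natural ester its mirror image. Reaction must occur at the allylic-alcohol alkene only.

14 ⇒ 13 ⇒ 11 + 12. The Z C2=C3 alkene is traced to an alkyne, and the C1–C2 bond (sp2–sp) is cut. This gives a vinyl iodide and a commercial alkyne, and the geometry of both diene double bonds becomes a matter of two stereospecific steps. The demand is retention in the coupling and a semihydrogenation that stops at the diene and spares the chain alkene.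

11 ⇒ 9. The C–I bond and the vinylic C–H bond are removed, which is the retron of hydroxyl-directed trans-hydroalumination and iodination of a propargylic alcohol. The trisubstituted alkene of defined geometry then comes from a simple alkynol. The demand is aluminium at the carbon remote from the hydroxyl.

9 ⇒ 6 + 7. The bond between the alkyne carbon and the first chain carbon is cut. This gives a commercial three-carbon unit and the chain bromide. The demand is C-alkylation, not O-alkylation, of the dianion.

6 ⇒ 5 ⇒ 4 ⇒ 1 + 2. The C–Br bond is traced to the alcohol, the E alkene to an alkyne, and the alkyne–CH2 bond is cut. This leaves two commercial compounds, and dissolving-metal reduction secures the E geometry. The demand is acetylide alkylation in the presence of an unprotected hydroxyl.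

## Other disconnections considered

Alternative 1: The cut removes the C1–O and C4–O bonds together and leads to the diene A1, (5R)-5-(tert-butyldimethylsilyloxy)-1-[(E)-heptadec-12-en-1-yl]cyclohexa-1,3-diene. Forward, photosensitised singlet oxygen would add across C1 and C4 in a suprafacial [4+2] reaction on the face remote from the C5 silyloxy group and give the endoperoxide A2. Reduction of the O–O bond (thiourea or zinc) and fluoride would complete the triol.
- In its favour: a concerted cycloaddition guarantees that the C1 and C4 oxygens are cis, and the quaternary carbinol is made without an organometallic addition or an epoxide. On the C1/C4 relationship this plan is better than the chosen one, where that relationship rests on a conformational relay without direct precedent. Two stereocentres are made in one step from one existing centre, which equals the chosen key step.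
- Against it here: A1 is a silyl ether of an arene hydrate and can lose silanol to give the alkylbenzene at any stage. An enantiopure diene with this substitution pattern needs a long preparation. Face selectivity rests on a single allylic substituent. The chain alkene has allylic hydrogens and can undergo the ene reaction with singlet oxygen. A2 has a C4–H next to the peroxide and is open to base-induced Kornblum–DeLaMare cleavage to a hydroxy enone.
- Comparison: the key step builds no C–C bond and no ring, so the whole carbocycle must exist beforehand, whereas the chosen closure makes the ring and two centres together. The three-step endgame is comparable to the two-step endgame of the chosen route, but access to A1 is expected to be longer than access to the open-chain dialdehyde.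

Alternative 2: The cut is the C2=C3 double bond, giving the acyclic diene A3, (3R,5R,6R)-3-[(E)-heptadec-12-en-1-yl]-5,6-bis[(4-methoxybenzyl)oxy]octa-1,7-dien-3-ol. Its two ether-bearing carbons would come from C3 and C4 of a 2-deoxyhexose of the D series. Forward, the second-generation Grubbs catalyst RuCl2(PCy3)(H2IMes)(=CHPh) would join the two vinyl groups with loss of ethylene to give A4, the 4,5-bis(4-methoxybenzyl) ether of the target. Oxidative removal of both ethers would follow.
- In its favour: closure of a cyclohexene from a 1,7-diene is among the most dependable ring formations and tolerates the free tertiary hydroxyl, so in reliability of ring closure this plan is better than the chosen one. The trans C4/C5 pair is taken from the chiral pool and is therefore secure, again a point on which it is better.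
- Against it here: the key step creates no stereocentre, so all three must be in place. C1 has to be made by adding a vinyl or alkyl metal to a β-alkoxy ketone under 1,3-induction; this is the same kind of remote control that is uncertain in the chosen plan, only moved to another step. The chain alkene is a second metathesis-active site and can be scrambled in geometry or position. The sugar has to be cut down and protected, which adds steps.
- Comparison: both plans close the six-membered ring in the last C–C-forming step. The chosen plan sets two centres there and needs one asymmetric reaction in all; this one needs none but carries two benzyl-type ethers on and off and is expected to be longer overall.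

Alternative 3: The cut is the C3–C4 bond, giving the iodo aldehyde A5, (2R,4R,5Z)-4-[(E)-heptadec-12-en-1-yl]-4-hydroxy-6-iodo-2-[(4-methoxybenzyl)oxy]hex-5-enal. Forward, CrCl2 with catalytic NiCl2 (Nozaki–Hiyama–Kishi conditions) would turn the Z-alkenyl iodide into an alkenylchromium species that adds to the aldehyde. This closes the ring and creates the C4 carbinol of A6, the 5-(4-methoxybenzyl) ether of the target; removal of the ether would follow.
- In its favour: the reaction is selective for aldehydes, keeps alkene geometry and tolerates the free tertiary hydroxyl. It needs neither a Z-enal nor a β-silyloxy aldehyde, so in stability of the cyclisation substrate it is better than the chosen plan. Ring size and the type of bond formed (attack on the C4 carbonyl carbon) are equal.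
- Against it here: only one stereocentre is formed, and its sense depends on 1,2-induction from the α-alkoxy centre C5 inside a ring-forming transition state, which does not reliably favour the trans product. The α-alkoxy aldehyde can epimerise. C1 and C5 both need separate asymmetric steps, and the Z-iodoalkene next to a quaternary carbinol must be built. Several equivalents of a toxic chromium salt are consumed.
- Comparison: it makes one centre instead of two in the key step and needs two centres instead of one beforehand, so it is expected to be longer, while its key step is mechanistically the safer of the two.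

Key step: step 13

Remark: the working ring locants (C1 chain-bearing carbinol, C2=C3, C4, C5, C6) are also used for the corresponding atoms of open-chain compounds; D-(−)-diethyl tartrate and Cp2TiCl2 are taken as commercial reagents.

## Route

Step 1
Reactants: 1 1-hexyne; 2 11-bromoundecan-1-ol
Product: 4 heptadec-12-yn-1-ol, via hex-1-ynyllithium 3 (not isolated)
Conditions: 1 (2.4 equiv), n-BuLi (2.2 equiv), THF–DMPU, −78 → 0 °C; then 2, 0 °C → rt
Reagents that add atoms: none
Why: SN2 alkylation of a lithium acetylide by a primary bromide; one extra equivalent of acetylide deprotonates the hydroxyl, whose lithium alkoxide is a spectator, and DMPU breaks up the aggregates.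

Step 2
Reactants: 4 heptadec-12-yn-1-ol
Product: 5 (E)-heptadec-12-en-1-ol
Conditions: Na, NH3(l)–THF, −33 °C; then NH4Cl
Reagents that add atoms: none
Why: Dissolving-metal reduction of an isolated dialkyl alkyne; the vinyl radical anion relaxes to the trans form before protonation, which fixes the E alkene, and the alkoxide is inert.

Step 3
Reactants: 5 (E)-heptadec-12-en-1-ol
Product: 6 (E)-17-bromoheptadec-5-ene
Conditions: CBr4, PPh3, CH2Cl2, 0 °C
Reagents that add atoms: carbon tetrabromide, BrC(Br)(Br)Br
Why: Appel reaction; bromide displaces the oxyphosphonium group at the primary carbon and the remote alkene is untouched.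

Step 4
Reactants: 6 (E)-17-bromoheptadec-5-ene; 7 propargyl alcohol
Product: 9 (E)-icos-15-en-2-yn-1-ol, via dilithiated propargyl alcohol 8 (not isolated)
Conditions: 7 (3 equiv), n-BuLi (6 equiv), THF–DMPU, −78 → 0 °C; then 6, 0 °C → rt
Reagents that add atoms: none
Why: C-alkylation of the propargyl alcohol dianion; the acetylide carbon is far more nucleophilic than the alkoxide oxygen, so the primary bromide is displaced at carbon.

Step 5
Reactants: 9 (E)-icos-15-en-2-yn-1-ol
Product: 11 (2Z,15E)-3-iodoicosa-2,15-dien-1-ol, via cyclic alkenylaluminate 10 (not isolated)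
Conditions: NaAlH2(OCH2CH2OCH3)2, THF, 0 °C → rt; EtOAc; then I2, −78 → 0 °C
Reagents that add atoms: iodine, II
Why: Hydroxyl-directed trans-hydroalumination of a propargylic alcohol puts aluminium on C3 in a five-membered oxaaluminacycle, and iodinolysis with retention gives the (Z)-3-iodo allylic alcohol; the isolated alkene is not hydroaluminated.

Step 6
Reactants: 11 (2Z,15E)-3-iodoicosa-2,15-dien-1-ol; 12 tert-butyldimethyl(prop-2-ynyloxy)silane
Product: 13 (Z)-6-[(tert-butyldimethylsilyl)oxy]-3-[(E)-heptadec-12-en-1-yl]hex-2-en-4-yn-1-ol
Conditions: PdCl2(PPh3)2 (cat.), CuI (cat.), Et3N, THF, rt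
Reagents that add atoms: none
Why: Sonogashira coupling; oxidative addition and reductive elimination at palladium keep the alkene geometry, so the alkynyl group ends cis to CH2OH, and the free hydroxyl is tolerated.

Step 7
Reactants: 13 (Z)-6-[(tert-butyldimethylsilyl)oxy]-3-[(E)-heptadec-12-en-1-yl]hex-2-en-4-yn-1-ol
Product: 14 (2Z,4Z)-6-[(tert-butyldimethylsilyl)oxy]-3-[(E)-heptadec-12-en-1-yl]hexa-2,4-dien-1-ol
Conditions: H2 (1 atm), Pd/CaCO3 poisoned with Pb(OAc)2 (Lindlar catalyst), quinoline, EtOAc, rt
Reagents that add atoms: none
Why: Lindlar semihydrogenation; syn delivery of hydrogen to the alkyne on the poisoned surface gives the Z alkene, and the isolated chain alkene is not reduced under these conditions.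

Step 8
Reactants: 14 (2Z,4Z)-6-[(tert-butyldimethylsilyl)oxy]-3-[(E)-heptadec-12-en-1-yl]hexa-2,4-dien-1-ol
Product: 15 [(2R,3S)-3-{(Z)-3-[(tert-butyldimethylsilyl)oxy]prop-1-en-1-yl}-3-[(E)-heptadec-12-en-1-yl]oxiran-2-yl]methanol
Conditions: Ti(OiPr)4 (cat.), D-(−)-diethyl tartrate (cat.), t-BuOOH, 4 Å MS, CH2Cl2, −20 °C
Reagents that add atoms: tert-butyl hydroperoxide, CC(C)(C)OO
Why: Sharpless asymmetric epoxidation; the titanium–tartrate complex binds the allylic alcohol and D-(−)-tartrate delivers oxygen to the face that makes the CH2OH-bearing carbon R, and since the alkenyl group is cis and the chain trans to CH2OH the quaternary carbon is set as required for C1 (S here, R after step 9 by a change of priorities only). Only the allylic-alcohol alkene reacts.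

Step 9
Reactants: 15 [(2R,3S)-3-{(Z)-3-[(tert-butyldimethylsilyl)oxy]prop-1-en-1-yl}-3-[(E)-heptadec-12-en-1-yl]oxiran-2-yl]methanol
Product: 16 (3R,4Z)-6-[(tert-butyldimethylsilyl)oxy]-3-[(E)-heptadec-12-en-1-yl]hex-4-ene-1,3-diol
Conditions: NaAlH2(OCH2CH2OCH3)2, THF, 0 °C; then aq. potassium sodium tartrate
Reagents that add atoms: none
Why: Hydroxyl-directed hydride opening of a 2,3-epoxy alcohol; the alkoxyaluminium hydride delivers hydride intramolecularly to the epoxide carbon next to CH2OH (ring C6) to give the 1,3-diol, and the C1–O bond is not broken, so the configuration is retained.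

Step 10
Reactants: 16 (3R,4Z)-6-[(tert-butyldimethylsilyl)oxy]-3-[(E)-heptadec-12-en-1-yl]hex-4-ene-1,3-diol
Product: 17 (3R,4Z)-3-[(E)-heptadec-12-en-1-yl]hex-4-ene-1,3,6-triol
Conditions: Bu4NF, THF, 0 °C → rt
Reagents that add atoms: none
Why: Fluoride-mediated cleavage of a primary silyl ether; the non-acidic conditions leave the tertiary allylic alcohol and the Z-ene-1,4-diol unit intact.

Step 11
Reactants: 17 (3R,4Z)-3-[(E)-heptadec-12-en-1-yl]hex-4-ene-1,3,6-triol
Product: 18 (3R,4Z)-3-[(E)-heptadec-12-en-1-yl]-1,3,6-tris[(triethylsilyl)oxy]hex-4-ene
Conditions: Et3SiOTf (3.5 equiv), 2,6-lutidine, CH2Cl2, −78 → 0 °C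
Reagents that add atoms: triethylsilyl trifluoromethanesulfonate, CC[Si](CC)(CC)OS(=O)(=O)C(F)(F)F
Why: Exhaustive silylation with a silyl triflate, which is reactive enough for the tertiary allylic hydroxyl; the hindered base keeps the medium non-acidic so the carbinol does not ionise.

Step 12
Reactants: 18 (3R,4Z)-3-[(E)-heptadec-12-en-1-yl]-1,3,6-tris[(triethylsilyl)oxy]hex-4-ene
Product: 20 (2Z,4R)-4-[(E)-heptadec-12-en-1-yl]-4-[(triethylsilyl)oxy]hex-2-enedial, via bis(alkoxysulfonium) dichloride 19 (not isolated)
Conditions: (COCl)2, DMSO, CH2Cl2, −78 → −30 °C; then Et3N, −78 → −20 °C; cold pH 7 buffer; used at once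
Reagents that add atoms: none
Why: Swern oxidation applied directly to primary triethylsilyl ethers, a known selective deprotection–oxidation; chlorodimethylsulfonium attacks the two unhindered primary ether oxygens with loss of Et3SiCl, the amine converts the alkoxysulfonium ions into aldehydes, and the tertiary silyl ether is too hindered to react. Because C1 is quaternary the Z-enal has no γ-hydrogen and cannot isomerise through a dienolate.

Step 13
Reactants: 20 (2Z,4R)-4-[(E)-heptadec-12-en-1-yl]-4-[(triethylsilyl)oxy]hex-2-enedial
Product: 21 (1R,2R,5R)-5-[(E)-heptadec-12-en-1-yl]-5-[(triethylsilyl)oxy]cyclohex-3-ene-1,2-diol (the C1 triethylsilyl ether of 22)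
Conditions: Cp2TiPh (3 equiv; from Cp2TiCl2, i-PrMgCl then PhMgBr), THF, −78 → 0 °C, 20 added slowly; then pH 7 buffer
Reagents that add atoms: none
Why: Each aldehyde oxygen binds a trivalent titanium centre and accepts one electron; the enal is reduced first to a titanium-bound allylic ketyl, whose carbinyl carbon C4 attacks the titanium-activated C5 carbonyl as the second metal delivers its electron, so C4–C5 forms and a bis(titanoxy) diolate of tetravalent titanium results, which is hydrolysed on work-up. The closest known reaction type is the trans-selective cyclisation of aliphatic 1,6-dialdehydes to cyclohexane-1,2-diols by Cp2TiPh, together with the pinacol coupling of conjugated aldehydes by trivalent titanocenes. The single ring closes in a six-membered mode that is exo with respect to the C5 carbonyl (6-exo-trig); attack through C2 of the allylic ketyl would need a four-membered ring, and the Z C2=C3 bond holds C4 within reach of C5. The C4/C5 relationship is controlled by the two bulky Cp2(Ph)Ti–O groups, which cannot share one metal and keep apart in the closing transition state, so both oxygens take equatorial-type positions on opposite faces (trans). The sense relative to C1 is controlled by the half-chair of the forming cyclohexene: with the C17 chain pseudoequatorial and the smaller C1 silyloxy group pseudoaxial, the equatorial-type C4 oxygen lies on the face of the C1 oxygen, which corresponds to 4R,5R. The step needs chemoselectivity (the silyl ether and the isolated alkene are not reducible by the reagent), regioselectivity (C4, not C2) and two diastereoselectivities; the substrate secures the first three, whereas the 1,4-relay from C1 has no direct precedent and is the open point. Slow addition of 20 to excess reagent keeps the coupling intramolecular.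

Step 14
Reactants: 21 (1R,2R,5R)-5-[(E)-heptadec-12-en-1-yl]-5-[(triethylsilyl)oxy]cyclohex-3-ene-1,2-diol
Product: 22 (1R,2R,4R)-4-[(E)-heptadec-12-en-1-yl]cyclohex-5-ene-1,2,4-triol (working locants 1R,4R,5R; CNP0317923.1)
Conditions: Bu4NF, THF, 0 °C
Reagents that add atoms: none
Why: Fluoride cleavage of the tertiary triethylsilyl ether; the non-acidic conditions avoid ionisation of the allylic carbinols and dehydration towards an arene, and no stereocentre is touched.

## Compound list

1 | 1-hexyne | CCCCC#C | starting material
2 | 11-bromoundecan-1-ol | OCCCCCCCCCCCBr | starting material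
3 | hex-1-yn-1-yllithium (not isolated) | [Li]C#CCCCC | intermediate
4 | heptadec-12-yn-1-ol | CCCCC#CCCCCCCCCCCCO | intermediate
5 | (E)-heptadec-12-en-1-ol | CCCC/C=C/CCCCCCCCCCCO | intermediate
6 | (E)-17-bromoheptadec-5-ene | CCCC/C=C/CCCCCCCCCCCBr | intermediate
7 | propargyl alcohol (prop-2-yn-1-ol) | C#CCO | starting material
8 | dilithium salt of propargyl alcohol, C- and O-lithiated (not isolated) | [Li]C#CCO[Li] | intermediate
9 | (E)-icos-15-en-2-yn-1-ol | CCCC/C=C/CCCCCCCCCCCC#CCO | intermediate
10 | sodium 2,2-bis(2-methoxyethoxy)-3-[(E)-heptadec-12-en-1-yl]-2,5-dihydro-1,2-oxaaluminol-2-uide, the cyclic alkenylaluminate (not isolated) | [Na+].CCCC/C=C/CCCCCCCCCCCC1=CCO[Al-]1(OCCOC)OCCOC | intermediate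
11 | (2Z,15E)-3-iodoicosa-2,15-dien-1-ol | CCCC/C=C/CCCCCCCCCCC/C(I)=C/CO | intermediate
12 | tert-butyldimethyl(prop-2-ynyloxy)silane | C#CCO[Si](C)(C)C(C)(C)C | starting material
13 | (Z)-6-[(tert-butyldimethylsilyl)oxy]-3-[(E)-heptadec-12-en-1-yl]hex-2-en-4-yn-1-ol | CCCC/C=C/CCCCCCCCCCC/C(=C/CO)C#CCO[Si](C)(C)C(C)(C)C | intermediate
14 | (2Z,4Z)-6-[(tert-butyldimethylsilyl)oxy]-3-[(E)-heptadec-12-en-1-yl]hexa-2,4-dien-1-ol | CCCC/C=C/CCCCCCCCCCC/C(=C/CO)/C=C\CO[Si](C)(C)C(C)(C)C | intermediate
15 | [(2R,3S)-3-{(Z)-3-[(tert-butyldimethylsilyl)oxy]prop-1-en-1-yl}-3-[(E)-heptadec-12-en-1-yl]oxiran-2-yl]methanol | CCCC/C=C/CCCCCCCCCCC[C@@]1(/C=C\CO[Si](C)(C)C(C)(C)C)O[C@@H]1CO | intermediate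
16 | (3R,4Z)-6-[(tert-butyldimethylsilyl)oxy]-3-[(E)-heptadec-12-en-1-yl]hex-4-ene-1,3-diol | CCCC/C=C/CCCCCCCCCCC[C@](O)(/C=C\CO[Si](C)(C)C(C)(C)C)CCO | intermediate
17 | (3R,4Z)-3-[(E)-heptadec-12-en-1-yl]hex-4-ene-1,3,6-triol | CCCC/C=C/CCCCCCCCCCC[C@](O)(/C=C\CO)CCO | intermediate
18 | (3R,4Z)-3-[(E)-heptadec-12-en-1-yl]-1,3,6-tris[(triethylsilyl)oxy]hex-4-ene | CCCC/C=C/CCCCCCCCCCC[C@](O[Si](CC)(CC)CC)(/C=C\CO[Si](CC)(CC)CC)CCO[Si](CC)(CC)CC | intermediate
19 | bis(dimethylsulfonio) ether of the 1,6-diol derived from 18, dichloride, C3 triethylsilyl ether retained (not isolated) | CCCC/C=C/CCCCCCCCCCC[C@](O[Si](CC)(CC)CC)(/C=C\CO[S+](C)C)CCO[S+](C)C.[Cl-].[Cl-] | intermediate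
20 | (2Z,4R)-4-[(E)-heptadec-12-en-1-yl]-4-[(triethylsilyl)oxy]hex-2-enedial | CCCC/C=C/CCCCCCCCCCC[C@](O[Si](CC)(CC)CC)(/C=C\C=O)CC=O | intermediate
21 | (1R,2R,5R)-5-[(E)-heptadec-12-en-1-yl]-5-[(triethylsilyl)oxy]cyclohex-3-ene-1,2-diol | CCCC/C=C/CCCCCCCCCCC[C@]1(O[Si](CC)(CC)CC)C=C[C@@H](O)[C@H](O)C1 | intermediate
22 | (1R,2R,4R)-4-[(E)-heptadec-12-en-1-yl]cyclohex-5-ene-1,2,4-triol | CCCC/C=C/CCCCCCCCCCC[C@]1(O)C=C[C@@H](O)[C@H](O)C1 | target

## Step count and least certain steps

Total step count: 14. Longest linear sequence: 14 steps (from 1 and 2 to 22; 7 and 12 enter as commercial compounds).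

Step 13 (key step). Two processes are most likely to fail.
- The titanium-bound allylic ketyl can lose its Z geometry before it closes, after which only intermolecular coupling or simple reduction remains.
- The distant C1 centre may discriminate poorly between the two faces, giving both trans-diols, or the closure may leak to the cis-diol.

Fallback, setting out from 20 and coming back at 21: a chelate-controlled closure followed by inversion at C4. SmI2 (THF, t-BuOH, −78 °C) reduces both carbonyls, bridges the two oxygens on one samarium and should close the same bond to the cis-diol (1R,2S,5R)-5-[(E)-heptadec-12-en-1-yl]-5-[(triethylsilyl)oxy]cyclohex-3-ene-1,2-diol F1. MnO2 (CH2Cl2) would then oxidise only the allylic C4 carbinol to (4R,6R)-4-[(E)-heptadec-12-en-1-yl]-6-hydroxy-4-[(triethylsilyl)oxy]cyclohex-2-en-1-one F2. Me4NBH(OAc)3 (MeCN–AcOH, −20 °C) would deliver hydride from the C5 oxygen on its own face, so the new C4 hydroxyl comes out trans to it, which is 21. The sequence corrects a wrong C4 centre whatever its origin, but it presupposes that C5 forms with the required sense relative to C1.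

Step 12. The amine stage can cause β-elimination of triethylsilanol from the β-silyloxy aldehyde (the leaving group is tertiary and allylic) and Z to E isomerisation of the enal by reversible conjugate addition. The allylic alkoxysulfonium ion can also be displaced by chloride before it is oxidised.

Fallback, setting out from 18 and coming back at 20: separate the unmasking from the oxidation. PPTS in MeOH–CH2Cl2 at 0 °C should remove only the two primary silyl ethers and give (3R,4Z)-3-[(E)-heptadec-12-en-1-yl]-3-[(triethylsilyl)oxy]hex-4-ene-1,6-diol F3. Dess–Martin periodinane with NaHCO3 in CH2Cl2 at 0 °C then oxidises both primary alcohols without base and gives 20.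

Step 8. Oxygen transfer may be slow and poorly face-selective, because the cis substituent on the carbon that becomes C1 is an alkenyl group crowding the titanium-bound peroxide. The tertiary vinyl epoxide can also be opened by the Lewis-acidic titanium species during the reaction or the work-up.

Fallback, setting out from 13 and coming back at 15: epoxidise before the alkyne is reduced. The same Ti(OiPr)4/D-(−)-diethyl tartrate/t-BuOOH system applied to the enynol, whose linear alkynyl substituent is smaller and whose epoxide ionises less readily, should give [(2R,3S)-3-{3-[(tert-butyldimethylsilyl)oxy]prop-1-yn-1-yl}-3-[(E)-heptadec-12-en-1-yl]oxiran-2-yl]methanol F4. Semihydrogenation over Pd/CaCO3 poisoned with Pb(OAc)2 and quinoline then gives 15.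

Step 9. Hydride delivery may be misdirected, either in the conjugate (SN2′) sense through the adjacent Z alkene or to the quaternary epoxide carbon, so the 1,3-diol is not formed cleanly.

Fallback, setting out from 15 and coming back at 16: replace hydride opening by reductive ring opening and hydroboration.
- I2, PPh3 and imidazole convert the hydroxyl into the iodide (2S,3S)-2-[(E)-heptadec-12-en-1-yl]-3-(iodomethyl)-2-{(Z)-3-[(tert-butyldimethylsilyl)oxy]prop-1-en-1-yl}oxirane F5.
- Zinc dust in ethanol opens the epoxide by β-elimination, without touching the C1–O bond, to give (3R,4Z)-6-[(tert-butyldimethylsilyl)oxy]-3-[(E)-heptadec-12-en-1-yl]hexa-1,4-dien-3-ol F6.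
- 9-BBN followed by NaOH/H2O2 hydroborates only the terminal vinyl group in the anti-Markovnikov sense and gives 16.

## Further compounds

F1 | step 13 | (1R,2S,5R)-5-[(E)-heptadec-12-en-1-yl]-5-[(triethylsilyl)oxy]cyclohex-3-ene-1,2-diol | CCCC/C=C/CCCCCCCCCCC[C@]1(O[Si](CC)(CC)CC)C=C[C@H](O)[C@H](O)C1
F2 | step 13 | (4R,6R)-4-[(E)-heptadec-12-en-1-yl]-6-hydroxy-4-[(triethylsilyl)oxy]cyclohex-2-en-1-one | CCCC/C=C/CCCCCCCCCCC[C@]1(O[Si](CC)(CC)CC)C=CC(=O)[C@H](O)C1
F3 | step 12 | (3R,4Z)-3-[(E)-heptadec-12-en-1-yl]-3-[(triethylsilyl)oxy]hex-4-ene-1,6-diol | CCCC/C=C/CCCCCCCCCCC[C@](O[Si](CC)(CC)CC)(/C=C\CO)CCO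
F4 | step 8 | [(2R,3S)-3-{3-[(tert-butyldimethylsilyl)oxy]prop-1-yn-1-yl}-3-[(E)-heptadec-12-en-1-yl]oxiran-2-yl]methanol | CCCC/C=C/CCCCCCCCCCC[C@@]1(C#CCO[Si](C)(C)C(C)(C)C)O[C@@H]1CO
F5 | step 9 | (2S,3S)-2-[(E)-heptadec-12-en-1-yl]-3-(iodomethyl)-2-{(Z)-3-[(tert-butyldimethylsilyl)oxy]prop-1-en-1-yl}oxirane | CCCC/C=C/CCCCCCCCCCC[C@@]1(/C=C\CO[Si](C)(C)C(C)(C)C)O[C@@H]1CI
F6 | step 9 | (3R,4Z)-6-[(tert-butyldimethylsilyl)oxy]-3-[(E)-heptadec-12-en-1-yl]hexa-1,4-dien-3-ol | CCCC/C=C/CCCCCCCCCCC[C@](O)(/C=C\CO[Si](C)(C)C(C)(C)C)C=C
A1 | alternative 1 | (5R)-5-(tert-butyldimethylsilyloxy)-1-[(E)-heptadec-12-en-1-yl]cyclohexa-1,3-diene | CCCC/C=C/CCCCCCCCCCCC1=CC=C[C@H](O[Si](C)(C)C(C)(C)C)C1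
A2 | alternative 1 | 8-(tert-butyldimethylsilyloxy)-1-[(E)-heptadec-12-en-1-yl]-2,3-dioxabicyclo[2.2.2]oct-5-ene, peroxide bridge anti to the silyloxy group | CCCC/C=C/CCCCCCCCCCC[C@@]12C=C[C@@H](OO1)[C@H](O[Si](C)(C)C(C)(C)C)C2
A3 | alternative 2 | (3R,5R,6R)-3-[(E)-heptadec-12-en-1-yl]-5,6-bis[(4-methoxybenzyl)oxy]octa-1,7-dien-3-ol | CCCC/C=C/CCCCCCCCCCC[C@](O)(C=C)C[C@@H](OCc1ccc(OC)cc1)[C@H](OCc1ccc(OC)cc1)C=C
A4 | alternative 2 | 4,5-bis(4-methoxybenzyl) ether of the target triol (working locants) | CCCC/C=C/CCCCCCCCCCC[C@]1(O)C=C[C@@H](OCc2ccc(OC)cc2)[C@H](OCc2ccc(OC)cc2)C1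
A5 | alternative 3 | (2R,4R,5Z)-4-[(E)-heptadec-12-en-1-yl]-4-hydroxy-6-iodo-2-[(4-methoxybenzyl)oxy]hex-5-enal | CCCC/C=C/CCCCCCCCCCC[C@](O)(/C=C\I)C[C@@H](OCc1ccc(OC)cc1)C=O
A6 | alternative 3 | 5-(4-methoxybenzyl) ether of the target triol (working locants) | CCCC/C=C/CCCCCCCCCCC[C@]1(O)C=C[C@@H](O)[C@H](OCc2ccc(OC)cc2)C1
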